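**Strategy.** Ring B (C5–C6–C7–C8–C9–C10) is formed last. Disconnecting C9–C10 and letting C9 leave the ring gives a ring-B-nor trans-hydrindane whose C8 carries the whole side chain as an exocyclic C8=C9 alkylidene. Oxidation with trivalent thallium shifts the quaternary C10 from C8 to C9: one operation enlarges the cyclopentane to the cyclohexanone, makes the hindered C9–C10 bond, creates the C8 carbonyl (the later exocyclic methylene carbon) and merges both alkene isomers into one epimerisable C9 centre. The step exploits C8 flanked by C9–H and quaternary C10 in ring B. The hydrindanone comes from dehydroabietic acid (C4, C5, C10 kept; aromatic ring cleaved; Dieckmann closure), the side chain from (R)-citronellic acid.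

Key step: step 11

Remark: labdane numbering of the target is used for all intermediates (C18 = 4α-CH2O, C19 = 4β-CH3, C20 = 10β-CH3; in the hydrindane series C8 is the carbon on C10 that becomes the ring-B carbonyl). Dehydroabietic acid and (R)-citronellic acid are taken as commercial single enantiomers.

Step 1
Reactants: 1 dehydroabietic acid
Product: 2 dehydroabietinol [(1R,4aS,10aR)-1,4a-dimethyl-7-(propan-2-yl)-1,2,3,4,4a,9,10,10a-octahydrophenanthren-1-yl]methanol
Conditions: LiAlH4, THF, 0 °C → reflux; aq. NaOH work-up
Reagents that add atoms: none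
Why: LiAlH4 reduces the hindered C18 carboxylic acid to the primary alcohol (hydride reduction of a carboxylic acid), which differentiates C18 from the two carboxyl groups created in step 3 and leaves C4, C5 and C10 untouched.

Step 2
Reactants: 2 dehydroabietinol
Product: 3 18-(triisopropylsilyloxy)abieta-8,11,13-triene
Conditions: TIPSOTf, 2,6-lutidine, CH2Cl2, 0 °C → rt
Reagents that add atoms: triisopropylsilyl trifluoromethanesulfonate, CC(C)[Si](C(C)C)(C(C)C)OS(=O)(=O)C(F)(F)F
Why: Silylation with the silyl triflate (silyl ether protection) masks the neopentyl C18 hydroxyl in a form that should survive ozone, alkoxide, ylides and brief mild acid, and prevents lactonisation onto the C10 carboxyl once ring B is opened.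

Step 3
Reactants: 3 18-(triisopropylsilyloxy)abieta-8,11,13-triene
Product: 4 seco-diacid 3-[(1S,2S,6R)-2-carboxy-2,6-dimethyl-6-[(triisopropylsilyloxy)methyl]cyclohexyl]propanoic acid
Conditions: O3/O2, CH2Cl2–AcOH, 0 °C → rt, to full consumption; then 30% H2O2, aq. NaOH, 0 °C → rt; HCl to pH 3
Reagents that add atoms: ozone, [O-][O+]=O; hydrogen peroxide, OO
Why: Exhaustive ozonolysis of the trialkylbenzene ring followed by oxidative cleavage of the resulting α-dicarbonyl units (arene ozonolysis, oxidative work-up) should leave only the two ipso carbons as carboxyl groups, one on C10 and one at the end of the C6–C7 chain, and removes C11–C14 and the isopropyl group as formic and 2-methylpropanoic acid while C4, C5 and C10 keep their configuration.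

Step 4
Reactants: 4 seco-diacid
Product: 5 dimethyl ester of 4
Conditions: MeI, K2CO3, DMF, rt
Reagents that add atoms: iodomethane, CI
Why: SN2 methylation of the dipotassium dicarboxylate (carboxylate O-alkylation) esterifies even the hindered tertiary carboxyl on C10 without acid.

Step 5
Reactants: 5 dimethyl ester
Product: 6 β-keto ester methyl (3aS,4R,7aS)-4,7a-dimethyl-1-oxo-4-[(triisopropylsilyloxy)methyl]octahydro-1H-indene-2-carboxylate (C7 epimers and enol)
Conditions: t-BuOK, THF, 0 °C → reflux; AcOH quench
Reagents that add atoms: none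
Why: Dieckmann condensation: C7 is the only enolisable position, so its ester enolate acylates the ester on quaternary C10 and closes the trans-fused cyclopentanone, the equilibrium being pulled by deprotonation of the β-keto ester.

Step 6
Reactants: 6 β-keto ester
Product: 7 hydrindanone (3aS,4R,7aS)-4,7a-dimethyl-4-[(triisopropylsilyloxy)methyl]octahydro-1H-inden-1-one (trans-fused; 5α-H, 10β-CH3)
Conditions: LiCl, DMSO, H2O, 150 °C
Reagents that add atoms: none
Why: Krapcho dealkoxycarbonylation (chloride attack on the ester methyl, loss of CO2) removes the superfluous carboxyl carbon under neutral conditions and leaves the ketone C8 attached to quaternary C10.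

Step 7
Reactants: 8 (R)-citronellic acid [(3R)-3,7-dimethyloct-6-enoic acid]
Product: 9 (3R)-6-hydroxy-3-methylhexanoic acid
Conditions: O3, CH2Cl2/MeOH, −78 °C; then NaBH4, −78 °C → rt; aq. HCl
Reagents that add atoms: ozone, [O-][O+]=O
Why: Ozonolysis of the trisubstituted alkene with reductive NaBH4 work-up cuts off the isopropylidene unit and gives the primary alcohol at the future C9, while the future C13 stereocentre, β to the carboxyl group, cannot epimerise.

Step 8
Reactants: 9 (3R)-6-hydroxy-3-methylhexanoic acid
Product: 10 (3R)-6-bromo-3-methylhexanoic acid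
Conditions: 48% aq. HBr, H2SO4 (cat.), 100 °C
Reagents that add atoms: hydrogen bromide, Br
Why: Acid-promoted SN2 substitution of the primary alcohol (or of any ε-lactone formed from it) by bromide gives the ω-bromo acid.

Step 9
Reactants: 10 (3R)-6-bromo-3-methylhexanoic acid
Product: 11 [(4R)-5-carboxy-4-methylpentyl]triphenylphosphonium bromide
Conditions: PPh3, MeCN, reflux
Reagents that add atoms: triphenylphosphine, c1ccc(cc1)P(c1ccccc1)c1ccccc1
Why: SN2 quaternisation of triphenylphosphine by the primary bromide gives the Wittig salt, as for other ω-carboxyalkyl phosphonium salts.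

Step 10
Reactants: 7 hydrindanone; 11 [(4R)-5-carboxy-4-methylpentyl]triphenylphosphonium bromide
Product: 13 alkylidene acid (3R)-6-[(3aR,4R,7aS)-4,7a-dimethyl-4-[(triisopropylsilyloxy)methyl]octahydro-1H-inden-1-ylidene]-3-methylhexanoic acid (E/Z mixture), via ylide carboxylate 12 (not isolated)
Conditions: 11 (2 equiv), t-BuOK (4.2 equiv), THF, rt, 1 h; then 7, reflux, 24 h; cold 1 M HCl work-up
Reagents that add atoms: none
Why: Wittig olefination with the non-stabilised ylide, protected from self-acylation by its carboxylate, should convert the hindered C8 ketone into the C8=C9 alkylidene as in the alkylidenation of 17-oxo steroids, and the alkene geometry is immaterial because both isomers converge in step 11.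

Step 11
Reactants: 13 alkylidene acid
Product: 16 (13R)-8-oxo-18-(triisopropylsilyloxy)-17-norlabdan-15-oic acid (9α-H), via methoxythallation adduct 14 (not isolated), via dimethyl ketal 15 (not isolated)
Conditions: Tl(NO3)3·3H2O (1.1 equiv), MeOH, 0 °C, 15 min; filter; 0.5 M aq. HCl, THF, rt, 30 min; then NaOH, MeOH/H2O, 50 °C; HCl to pH 3
Reagents that add atoms: methanol, CO (carried in 14 and 15); water, O (carbonyl oxygen of 16)
Why: Trivalent thallium adds to the C8=C9 alkene in the Markovnikov sense (thallium on secondary C9, methanol on tertiary C8) to give 14, and heterolysis of the weak C9–Tl bond with loss of monovalent thallium is accompanied by a 1,2-shift of the electron-rich quaternary C10 from C8 to C9, pushed by the C8 methoxy group, so that C9 is inserted between C8 and C10 and the oxocarbenium ion is trapped as ketal 15, which dilute acid hydrolyses to the C8 ketone. The closest known reaction type is the oxidative ring enlargement of methylene- and alkylidenecycloalkanes to the homologous cycloalkanones by thallium trinitrate, a semipinacol-type shift. No ring is closed: ring B grows from the five-membered C5–C6–C7–C8–C10 ring to the six-membered C5–C6–C7–C8–C9–C10 ring by ring expansion, and C10 migrates with retention. The only new stereocentre, C9, lies α to the new ketone and is set under thermodynamic control by the hydroxide treatment, which should favour the equatorial 9β side chain (9α-H) and so merges both alkene isomers and both faces of attack into one product, while also saponifying any methyl ester formed in methanol. The step needs thallation at C9 and migration of C10 in preference to the C7 methylene; the higher substitution of C8 over C9 and the higher migratory aptitude of the fully substituted C10 should secure both, and methanol as solvent disfavours simple solvolysis to a glycol derivative.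

Step 12
Reactants: 16 (13R)-8-oxo-18-(triisopropylsilyloxy)-17-norlabdan-15-oic acid
Product: 17 (13R)-18-(triisopropylsilyloxy)labd-8(17)-en-15-oic acid
Conditions: Ph3PCH3Br (5 equiv), t-BuOK (5.5 equiv), toluene, rt → 90 °C; cold 1 M HCl work-up
Reagents that add atoms: methyltriphenylphosphonium bromide, [Br-].C[P+](c1ccccc1)(c1ccccc1)c1ccccc1
Why: Wittig methylenation of the hindered C8 ketone, the carboxylic acid being masked in situ as its potassium salt, installs C17, and any enolisation under the basic conditions can only return the thermodynamic 9α-H configuration.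

Step 13
Reactants: 17 (13R)-18-(triisopropylsilyloxy)labd-8(17)-en-15-oic acid
Product: 18 (13R)-18-hydroxylabd-8(17)-en-15-oic acid
Conditions: Bu4NF, THF, 50 °C; aq. NH4Cl, then HCl to pH 4
Reagents that add atoms: none
Why: Fluoride-induced cleavage of the Si–O bond (silyl ether deprotection) frees the C18 alcohol under non-acidic conditions that do not isomerise the exocyclic alkene.

Step 14
Reactants: 18 (13R)-18-hydroxylabd-8(17)-en-15-oic acid
Product: 20 (13R)-18-acetoxylabd-8(17)-en-15-oic acid (target), via mixed anhydride 19 (not isolated)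
Conditions: Ac2O, pyridine, DMAP (cat.), CH2Cl2, rt; then H2O/THF, rt
Reagents that add atoms: acetic anhydride, CC(=O)OC(C)=O
Why: DMAP-catalysed acetylation esterifies the primary C18 alcohol, and the mixed carboxylic anhydride formed at C15 is hydrolysed by water far faster than the acetate, which returns the free acid.

**Compound list**

1 | dehydroabietic acid, (1R,4aS,10aR)-1,4a-dimethyl-7-(propan-2-yl)-1,2,3,4,4a,9,10,10a-octahydrophenanthrene-1-carboxylic acid | C1C[C@H]2[C@](C)(C(=O)O)CCC[C@]2(C)c3ccc(C(C)C)cc31 | starting material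
2 | dehydroabietinol (abieta-8,11,13-trien-18-ol) | C1C[C@H]2[C@](C)(CO)CCC[C@]2(C)c3ccc(C(C)C)cc31 | intermediate
3 | 18-(triisopropylsilyloxy)abieta-8,11,13-triene | C1C[C@H]2[C@](C)(CO[Si](C(C)C)(C(C)C)C(C)C)CCC[C@]2(C)c3ccc(C(C)C)cc31 | intermediate
4 | seco-diacid, 3-[(1S,2S,6R)-2-carboxy-2,6-dimethyl-6-[(triisopropylsilyloxy)methyl]cyclohexyl]propanoic acid | OC(=O)CC[C@H]1[C@](C)(CO[Si](C(C)C)(C(C)C)C(C)C)CCC[C@]1(C)C(=O)O | intermediate
5 | dimethyl ester of 4 | COC(=O)CC[C@H]1[C@](C)(CO[Si](C(C)C)(C(C)C)C(C)C)CCC[C@]1(C)C(=O)OC | intermediate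
6 | β-keto ester, methyl (3aS,4R,7aS)-4,7a-dimethyl-1-oxo-4-[(triisopropylsilyloxy)methyl]octahydro-1H-indene-2-carboxylate (C7 epimers/enol) | COC(=O)C1C[C@H]2[C@](C)(CO[Si](C(C)C)(C(C)C)C(C)C)CCC[C@]2(C)C1=O | intermediate
7 | hydrindanone, (3aS,4R,7aS)-4,7a-dimethyl-4-[(triisopropylsilyloxy)methyl]octahydro-1H-inden-1-one (trans-fused) | C1C[C@H]2[C@](C)(CO[Si](C(C)C)(C(C)C)C(C)C)CCC[C@]2(C)C1=O | intermediate
8 | (R)-citronellic acid, (3R)-3,7-dimethyloct-6-enoic acid | CC(C)=CCC[C@@H](C)CC(=O)O | starting material
9 | (3R)-6-hydroxy-3-methylhexanoic acid | OCCC[C@@H](C)CC(=O)O | intermediate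
10 | (3R)-6-bromo-3-methylhexanoic acid | BrCCC[C@@H](C)CC(=O)O | intermediate
11 | [(4R)-5-carboxy-4-methylpentyl]triphenylphosphonium bromide | [Br-].OC(=O)C[C@H](C)CCC[P+](c1ccccc1)(c1ccccc1)c1ccccc1 | intermediate
12 | ylide carboxylate, potassium (3R)-3-methyl-6-(triphenylphosphoranylidene)hexanoate | [K+].[O-]C(=O)C[C@H](C)CCC=P(c1ccccc1)(c1ccccc1)c1ccccc1 | intermediate (not isolated)
13 | alkylidene acid, (3R)-6-[(3aR,4R,7aS)-4,7a-dimethyl-4-[(triisopropylsilyloxy)methyl]octahydro-1H-inden-1-ylidene]-3-methylhexanoic acid (C8=C9, E/Z mixture, geometry left open) | C1C[C@H]2[C@](C)(CO[Si](C(C)C)(C(C)C)C(C)C)CCC[C@]2(C)C1=CCC[C@@H](C)CC(=O)O | intermediate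
14 | methoxythallation adduct of 13 (C8–OCH3, C9–Tl(ONO2)2; C8 and C9 configuration open) | C1C[C@H]2[C@](C)(CO[Si](C(C)C)(C(C)C)C(C)C)CCC[C@]2(C)C1(OC)C(CC[C@@H](C)CC(=O)O)[Tl](O[N+](=O)[O-])O[N+](=O)[O-] | intermediate (not isolated)
15 | 8,8-dimethyl ketal of 16 (C9 epimers) | C1C[C@H]2[C@](C)(CO[Si](C(C)C)(C(C)C)C(C)C)CCC[C@]2(C)C(CC[C@@H](C)CC(=O)O)C1(OC)OC | intermediate (not isolated)
16 | (13R)-8-oxo-18-(triisopropylsilyloxy)-17-norlabdan-15-oic acid (5α-H, 9α-H, 10β-CH3) | C1C[C@H]2[C@](C)(CO[Si](C(C)C)(C(C)C)C(C)C)CCC[C@]2(C)[C@@H](CC[C@@H](C)CC(=O)O)C1=O | intermediate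
17 | (13R)-18-(triisopropylsilyloxy)labd-8(17)-en-15-oic acid | C=C1CC[C@H]2[C@](C)(CO[Si](C(C)C)(C(C)C)C(C)C)CCC[C@]2(C)[C@H]1CC[C@@H](C)CC(=O)O | intermediate
18 | (13R)-18-hydroxylabd-8(17)-en-15-oic acid | C=C1CC[C@H]2[C@](C)(CO)CCC[C@]2(C)[C@H]1CC[C@@H](C)CC(=O)O | intermediate
19 | mixed anhydride of 20 and acetic acid at C15 | C=C1CC[C@H]2[C@](C)(COC(C)=O)CCC[C@]2(C)[C@H]1CC[C@@H](C)CC(=O)OC(C)=O | intermediate (not isolated)
20 | (13R)-18-acetoxylabd-8(17)-en-15-oic acid, (3R)-5-[(1S,4aR,5R,8aR)-5-(acetoxymethyl)-5,8a-dimethyl-2-methylidenedecahydronaphthalen-1-yl]-3-methylpentanoic acid | C=C1CC[C@H]2[C@](C)(COC(C)=O)CCC[C@]2(C)[C@H]1CC[C@@H](C)CC(=O)O | target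

**Step count.** Total: 14 steps. Longest linear sequence: 11 steps (steps 1–6 and 10–14, from dehydroabietic acid); the side-chain branch is steps 7–9.

**Three steps most likely to fail**

1. Step 11 (key step). The organothallium intermediate may be captured by methanol without the 1,2-shift. The C7 methylene may migrate in place of C10, which would give the regioisomeric ketone. A free C8 cation could also trigger a Wagner–Meerwein shift of the C10 methyl. Fallback, setting out from 13 and returning at 16: dihydroxylation (OsO4 cat., N-methylmorpholine N-oxide, acetone/H2O) should give the C8,C9-diol F1. MsCl/pyridine at 0 °C should sulfonylate only the secondary C9 hydroxyl and give the hydroxy mesylate F2 (a mixed anhydride at C15 hydrolyses on work-up). LiClO4/CaCO3 in aqueous THF at 50 °C should then trigger the stereospecific pinacol-type shift of the C8–C10 bond antiperiplanar to the mesylate, without a free C8 cation. NaOH equilibration of C9 as in step 11 returns 16.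

2. Step 10. Attack of the bulky ylide on the neopentyl-type C8 carbonyl may be slow, and enolisation of 7 towards C7 may consume ylide and stall conversion. Fallback, setting out from 7 and returning at 13: condensation with 2,4,6-triisopropylbenzenesulfonyl hydrazide gives the trisylhydrazone F3. n-BuLi (2.2 equiv, THF, −78 → 0 °C; Shapiro reaction) generates the C8 vinyllithium (C7=C8). The aldehyde partner is made from 9 by Fischer esterification to methyl (3R)-6-hydroxy-3-methylhexanoate F4 and Swern oxidation to methyl (3R)-3-methyl-6-oxohexanoate F5. Addition of the vinyllithium to F5 at −78 °C gives the allylic alcohol F6. Mitsunobu reaction with 2-nitrobenzenesulfonylhydrazide (PPh3, diethyl azodicarboxylate) and loss of N2 from the allylic diazene transposes the double bond to C8=C9 and gives the alkylidene methyl ester F7. LiOH (THF/MeOH/H2O) returns 13.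

3. Step 3. Ozone may attack the trialkylbenzene ring too slowly, and competing oxidation of the benzylic C7 methylene would shorten the chain by one carbon. Fallback, setting out from 3 and returning at 4: Birch reduction (Li, NH3, t-BuOH, THF, −78 °C) should give the 8,12-diene F8. Ozonolysis at −78 °C (CH2Cl2/MeOH; Me2S) cleaves both isolated double bonds to the tetracarbonyl compound F9. NaIO4 (aq. dioxane, rt) then cleaves the two 1,3-dicarbonyl units at their active methylene groups to the two carboxyl groups of 4.

**Further compounds**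

F1 | step 11 | C8,C9-diol of 13 (C8 and C9 configuration open) | C1C[C@H]2[C@](C)(CO[Si](C(C)C)(C(C)C)C(C)C)CCC[C@]2(C)C1(O)C(O)CC[C@@H](C)CC(=O)O
F2 | step 11 | C8-hydroxy C9-mesylate of F1 | C1C[C@H]2[C@](C)(CO[Si](C(C)C)(C(C)C)C(C)C)CCC[C@]2(C)C1(O)C(OS(C)(=O)=O)CC[C@@H](C)CC(=O)O
F3 | step 10 | 2,4,6-triisopropylbenzenesulfonylhydrazone of 7 | C1C[C@H]2[C@](C)(CO[Si](C(C)C)(C(C)C)C(C)C)CCC[C@]2(C)C1=NNS(=O)(=O)c1c(C(C)C)cc(C(C)C)cc1C(C)C
F4 | step 10 | methyl (3R)-6-hydroxy-3-methylhexanoate | COC(=O)C[C@H](C)CCCO
F5 | step 10 | methyl (3R)-3-methyl-6-oxohexanoate | COC(=O)C[C@H](C)CCC=O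
F6 | step 10 | allylic alcohol (C7=C8 endocyclic, C9–OH, C9 epimers), methyl ester | C1C[C@H]2[C@](C)(CO[Si](C(C)C)(C(C)C)C(C)C)CCC[C@]2(C)C=1C(O)CC[C@@H](C)CC(=O)OC
F7 | step 10 | methyl ester of 13 (E/Z mixture) | C1C[C@H]2[C@](C)(CO[Si](C(C)C)(C(C)C)C(C)C)CCC[C@]2(C)C1=CCC[C@@H](C)CC(=O)OC
F8 | step 3 | 18-(triisopropylsilyloxy)abieta-8,12-diene | C1C[C@H]2[C@](C)(CO[Si](C(C)C)(C(C)C)C(C)C)CCC[C@]2(C)C3=C1CC(C(C)C)=CC3
F9 | step 3 | tetracarbonyl compound (C10–CO–CH2–CHO and C5–CH2CH2–CO–CH2–CO–CH(CH3)2) | CC(C)C(=O)CC(=O)CC[C@H]1[C@](C)(CO[Si](C(C)C)(C(C)C)C(C)C)CCC[C@]1(C)C(=O)CC=O
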